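**Plan**

- Retrosynthesis first removes the four phenolic MOM groups and puts two phenylsulfonyl groups back on C2 of the propane tether, then cuts both tether bonds, C1–C2 and C2–C3.
- C2 is the only skeletal carbon bonded to neither benzene ring and lies between two benzylic CH2 groups, so it can come from bis(phenylsulfonyl)methane acting as a CH2 dianion equivalent; C1 and C3 come from two benzyl chlorides.
- Ring A chloride goes back to 2,4-dihydroxybenzaldehyde: the aryl–C bond to the 1,1-dimethylallyl group is cut by a retro-Claisen to a 4-O-prenyl ether.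
- Ring B chloride goes back to 5-bromovanillin: both aryl–prenyl bonds are cut to a vicinal dibromide (Stille coupling).
- Forward: both benzene rings are bought and no ring is formed; the chain is joined at the linchpin carbon in one flask, ring B first and ring A second, followed by desulfonylation and MOM removal.
- Stereochemistry: the target has no stereocentre and no stereogenic double bond, so nothing has to be controlled.

Key step: step 13

Remark: all compounds of the route are achiral; chloride 9 is assumed to be too labile for chromatography and is carried into step 13 crude.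

**Route**

Step 1
Reactants: 1 2,4-dihydroxybenzaldehyde; 2 1-bromo-3-methylbut-2-ene (prenyl bromide)
Product: 3 2-hydroxy-4-[(3-methylbut-2-en-1-yl)oxy]benzaldehyde
Conditions: K2CO3 (1.1 equiv), acetone, reflux
Reagents that add atoms: none
Why: Williamson ether synthesis; the 2-hydroxyl is held in a hydrogen bond to the formyl group, so the freer and more acidic 4-hydroxyl should be alkylated selectively with one equivalent of 2.

Step 2
Reactants: 3 2-hydroxy-4-[(3-methylbut-2-en-1-yl)oxy]benzaldehyde
Product: 4 2-(methoxymethoxy)-4-[(3-methylbut-2-en-1-yl)oxy]benzaldehyde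
Conditions: MOMCl, iPr2NEt, CH2Cl2, 0 °C to rt
Reagents that add atoms: chloromethyl methyl ether (MOMCl), COCCl
Why: O-alkylation of the phenol with an α-chloro ether (MOM protection) breaks the chelate to the carbonyl, which would otherwise steer the coming rearrangement to C3, and installs a group that lasts to the end.

Step 3
Reactants: 4 2-(methoxymethoxy)-4-[(3-methylbut-2-en-1-yl)oxy]benzaldehyde
Product: 5 4-hydroxy-2-(methoxymethoxy)-5-(2-methylbut-3-en-2-yl)benzaldehyde
Conditions: PhNEt2, 190 °C, sealed tube
Reagents that add atoms: none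
Why: Aromatic Claisen rearrangement, a [3,3]-sigmatropic shift that delivers the prenyl unit with allylic inversion as a 1,1-dimethylallyl group; C5 should be preferred over C3, which is flanked by two oxygen substituents, and the basic amine solvent suppresses acid-induced cyclisation of the ortho-allyl phenol.

Step 4
Reactants: 5 4-hydroxy-2-(methoxymethoxy)-5-(2-methylbut-3-en-2-yl)benzaldehyde
Product: 6 2,4-bis(methoxymethoxy)-5-(2-methylbut-3-en-2-yl)benzaldehyde
Conditions: MOMCl, iPr2NEt, CH2Cl2, 0 °C to reflux
Reagents that add atoms: chloromethyl methyl ether (MOMCl), COCCl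
Why: MOM protection; the phenol para to the formyl group is acidic enough to be alkylated under amine base despite the neighbouring quaternary carbon.

Step 5
Reactants: 6 2,4-bis(methoxymethoxy)-5-(2-methylbut-3-en-2-yl)benzaldehyde
Product: 7 [2,4-bis(methoxymethoxy)-5-(2-methylbut-3-en-2-yl)phenyl]methanol
Conditions: NaBH4, MeOH, 0 °C
Reagents that add atoms: none
Why: Borohydride reduction of an aryl aldehyde to the benzylic alcohol; acetals and the terminal alkene are inert to hydride.

Step 6
Reactants: 7 [2,4-bis(methoxymethoxy)-5-(2-methylbut-3-en-2-yl)phenyl]methanol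
Product: 9 1-(chloromethyl)-2,4-bis(methoxymethoxy)-5-(2-methylbut-3-en-2-yl)benzene (ring A benzyl chloride), via ring A benzyl mesylate 8 (not isolated)
Conditions: MsCl, Et3N, LiCl, THF, 0 °C to rt
Reagents that add atoms: methanesulfonyl chloride, CS(=O)(=O)Cl (sulfonyl group in 8 only); lithium chloride, [Li+].[Cl-]
Why: Sulfonylation of the primary benzylic alcohol and in situ displacement of mesylate by chloride occur under basic conditions that spare the MOM acetals and the alkene; 9 is used at once without chromatography.

Step 7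
Reactants: 10 3-bromo-4-hydroxy-5-methoxybenzaldehyde (5-bromovanillin)
Product: 11 2,3-dibromo-4-hydroxy-5-methoxybenzaldehyde
Conditions: Br2 (1.1 equiv), Fe powder (cat.), NaOAc, AcOH, rt
Reagents that add atoms: bromine, BrBr
Why: Electrophilic aromatic bromination; of the two free positions, both meta to the hydroxyl, the one para to the methoxy group is open whereas the other is wedged between the formyl and methoxy groups, so the vicinal dibromide should form.

Step 8
Reactants: 11 2,3-dibromo-4-hydroxy-5-methoxybenzaldehyde
Product: 12 2,3-dibromo-4,5-dihydroxybenzaldehyde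
Conditions: BBr3, CH2Cl2, −78 °C to rt; then H2O
Reagents that add atoms: none
Why: Lewis-acid cleavage of the aryl methyl ether by BBr3 (boron coordinates the ether oxygen, bromide attacks the methyl group); aryl bromides and the aldehyde survive.

Step 9
Reactants: 12 2,3-dibromo-4,5-dihydroxybenzaldehyde
Product: 13 2,3-dibromo-4,5-bis(methoxymethoxy)benzaldehyde
Conditions: MOMCl (excess), iPr2NEt, CH2Cl2, 0 °C to rt
Reagents that add atoms: chloromethyl methyl ether (MOMCl), COCCl
Why: Twofold MOM protection of the catechol gives ethers that tolerate palladium catalysis, hydride, NaH and Mg.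

Step 10
Reactants: 13 2,3-dibromo-4,5-bis(methoxymethoxy)benzaldehyde; 14 tributyl(3-methylbut-2-en-1-yl)stannane (2.6 equiv)
Product: 15 4,5-bis(methoxymethoxy)-2,3-bis(3-methylbut-2-en-1-yl)benzaldehyde
Conditions: Pd(PPh3)4 (10 mol %), DMF, 100 °C
Reagents that add atoms: none
Why: Twofold Migita–Kosugi–Stille coupling: zerovalent palladium inserts into each C–Br bond (the one ortho to the formyl group first), the allylic stannane transmetalates, and reductive elimination at the less substituted allyl terminus should keep both side chains as linear prenyl groups.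

Step 11
Reactants: 15 4,5-bis(methoxymethoxy)-2,3-bis(3-methylbut-2-en-1-yl)benzaldehyde
Product: 16 [4,5-bis(methoxymethoxy)-2,3-bis(3-methylbut-2-en-1-yl)phenyl]methanol
Conditions: NaBH4, MeOH, 0 °C
Reagents that add atoms: none
Why: Borohydride reduction of the aldehyde; the trisubstituted alkenes and MOM ethers are untouched.

Step 12
Reactants: 16 [4,5-bis(methoxymethoxy)-2,3-bis(3-methylbut-2-en-1-yl)phenyl]methanol
Product: 18 1-(chloromethyl)-4,5-bis(methoxymethoxy)-2,3-bis(3-methylbut-2-en-1-yl)benzene (ring B benzyl chloride), via ring B benzyl mesylate 17 (not isolated)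
Conditions: MsCl, Et3N, LiCl, THF, 0 °C to rt
Reagents that add atoms: methanesulfonyl chloride, CS(=O)(=O)Cl (sulfonyl group in 17 only); lithium chloride, [Li+].[Cl-]
Why: Mesylation and chloride displacement at the benzylic carbon under non-acidic conditions, with no electrophilic chlorine source that could attack the prenyl alkenes.

Step 13
Reactants: 19 bis(phenylsulfonyl)methane (1.05 equiv); 18 ring B benzyl chloride (1.0 equiv); 9 ring A benzyl chloride (1.3 equiv)
Product: 21 1-[2,4-bis(methoxymethoxy)-5-(2-methylbut-3-en-2-yl)phenyl]-3-[4,5-bis(methoxymethoxy)-2,3-bis(3-methylbut-2-en-1-yl)phenyl]-2,2-bis(phenylsulfonyl)propane, via monobenzylated bis-sulfone 20 (not isolated)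
Conditions: NaH (1.05 equiv), DMF, 0 °C; 18, rt; then NaH (1.2 equiv), 0 °C; 9, rt to 50 °C
Reagents that add atoms: none
Why: NaH turns 19, a carbon acid stronger than a malonate, into a soft sodium carbanion that displaces chloride from 18 by SN2 benzylation to give 20; its remaining C–H is still acidic, so a second charge of NaH regenerates a carbanion in the same flask and this is benzylated by 9, completing both C–C bonds to the central tether carbon. The closest known reaction type is the stepwise dialkylation of bis(phenylsulfonyl)methane used as a methylene dianion equivalent. No ring is closed and no stereocentre arises, because the new quaternary carbon carries two identical phenylsulfonyl groups. The selectivity needed is hetero- over homo-dialkylation: a slight excess of the anion of 19 over 18 at 0 °C to rt should stop the first stage cleanly, since the crowded anion of 20 is a much poorer nucleophile than the anion of 19. Chloride 9, with ortho- and para-alkoxy groups, is the more ionisable electrophile and is therefore kept for the hindered second alkylation, and neither chloride has a β-hydrogen, so elimination cannot compete. Because the tether is assembled at the alkane oxidation level, no alkene or carbonyl has to be reduced later beside the three C=C bonds.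

Step 14
Reactants: 21 the 2,2-bis(phenylsulfonyl)propane from step 13
Product: 22 1-[2,4-bis(methoxymethoxy)-5-(2-methylbut-3-en-2-yl)phenyl]-3-[4,5-bis(methoxymethoxy)-2,3-bis(3-methylbut-2-en-1-yl)phenyl]propane (kazinol C tetrakis-MOM ether)
Conditions: Mg turnings (excess), MeOH, 50 °C
Reagents that add atoms: none
Why: Reductive desulfonylation by single-electron transfer from magnesium, each C–S bond being cleaved to sulfinate and a carbanion that methanol protonates; isolated alkenes and aryl MOM ethers are not reduced.

Step 15
Reactants: 22 kazinol C tetrakis-MOM ether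
Product: 23 kazinol C, 5-{3-[2,4-dihydroxy-5-(2-methylbut-3-en-2-yl)phenyl]propyl}-3,4-bis(3-methylbut-2-en-1-yl)benzene-1,2-diol
Conditions: aq. HCl (3 M), MeOH, 40 °C, argon
Reagents that add atoms: none
Why: Acid-catalysed acetal methanolysis removes all four MOM groups as dimethoxymethane; dilute acid at mild temperature should leave the prenyl and 1,1-dimethylallyl groups uncyclised, and argon protects the catechol.

**Compound list**

1 | 2,4-dihydroxybenzaldehyde | O=Cc1ccc(O)cc1O | starting material
2 | 1-bromo-3-methylbut-2-ene (prenyl bromide) | CC(C)=CCBr | starting material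
3 | 2-hydroxy-4-[(3-methylbut-2-en-1-yl)oxy]benzaldehyde | O=Cc1ccc(OCC=C(C)C)cc1O | intermediate
4 | 2-(methoxymethoxy)-4-[(3-methylbut-2-en-1-yl)oxy]benzaldehyde | COCOc1cc(OCC=C(C)C)ccc1C=O | intermediate
5 | 4-hydroxy-2-(methoxymethoxy)-5-(2-methylbut-3-en-2-yl)benzaldehyde | C=CC(C)(C)c1cc(C=O)c(OCOC)cc1O | intermediate
6 | 2,4-bis(methoxymethoxy)-5-(2-methylbut-3-en-2-yl)benzaldehyde | C=CC(C)(C)c1cc(C=O)c(OCOC)cc1OCOC | intermediate
7 | [2,4-bis(methoxymethoxy)-5-(2-methylbut-3-en-2-yl)phenyl]methanol | C=CC(C)(C)c1cc(CO)c(OCOC)cc1OCOC | intermediate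
8 | 2,4-bis(methoxymethoxy)-5-(2-methylbut-3-en-2-yl)benzyl methanesulfonate (ring A benzyl mesylate) | C=CC(C)(C)c1cc(COS(C)(=O)=O)c(OCOC)cc1OCOC | intermediate
9 | 1-(chloromethyl)-2,4-bis(methoxymethoxy)-5-(2-methylbut-3-en-2-yl)benzene (ring A benzyl chloride) | C=CC(C)(C)c1cc(CCl)c(OCOC)cc1OCOC | intermediate
10 | 3-bromo-4-hydroxy-5-methoxybenzaldehyde (5-bromovanillin) | COc1cc(C=O)cc(Br)c1O | starting material
11 | 2,3-dibromo-4-hydroxy-5-methoxybenzaldehyde | COc1cc(C=O)c(Br)c(Br)c1O | intermediate
12 | 2,3-dibromo-4,5-dihydroxybenzaldehyde | O=Cc1cc(O)c(O)c(Br)c1Br | intermediate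
13 | 2,3-dibromo-4,5-bis(methoxymethoxy)benzaldehyde | COCOc1cc(C=O)c(Br)c(Br)c1OCOC | intermediate
14 | tributyl(3-methylbut-2-en-1-yl)stannane | CCCC[Sn](CCCC)(CCCC)CC=C(C)C | starting material
15 | 4,5-bis(methoxymethoxy)-2,3-bis(3-methylbut-2-en-1-yl)benzaldehyde | COCOc1cc(C=O)c(CC=C(C)C)c(CC=C(C)C)c1OCOC | intermediate
16 | [4,5-bis(methoxymethoxy)-2,3-bis(3-methylbut-2-en-1-yl)phenyl]methanol | COCOc1cc(CO)c(CC=C(C)C)c(CC=C(C)C)c1OCOC | intermediate
17 | 4,5-bis(methoxymethoxy)-2,3-bis(3-methylbut-2-en-1-yl)benzyl methanesulfonate (ring B benzyl mesylate) | COCOc1cc(COS(C)(=O)=O)c(CC=C(C)C)c(CC=C(C)C)c1OCOC | intermediate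
18 | 1-(chloromethyl)-4,5-bis(methoxymethoxy)-2,3-bis(3-methylbut-2-en-1-yl)benzene (ring B benzyl chloride) | COCOc1cc(CCl)c(CC=C(C)C)c(CC=C(C)C)c1OCOC | intermediate
19 | bis(phenylsulfonyl)methane | O=S(=O)(CS(=O)(=O)c1ccccc1)c1ccccc1 | starting material
20 | 1-[2,2-bis(phenylsulfonyl)ethyl]-4,5-bis(methoxymethoxy)-2,3-bis(3-methylbut-2-en-1-yl)benzene (monobenzylated bis-sulfone) | COCOc1cc(CC(S(=O)(=O)c2ccccc2)S(=O)(=O)c2ccccc2)c(CC=C(C)C)c(CC=C(C)C)c1OCOC | intermediate
21 | 1-[2,4-bis(methoxymethoxy)-5-(2-methylbut-3-en-2-yl)phenyl]-3-[4,5-bis(methoxymethoxy)-2,3-bis(3-methylbut-2-en-1-yl)phenyl]-2,2-bis(phenylsulfonyl)propane | C=CC(C)(C)c1cc(CC(Cc2cc(OCOC)c(OCOC)c(CC=C(C)C)c2CC=C(C)C)(S(=O)(=O)c2ccccc2)S(=O)(=O)c2ccccc2)c(OCOC)cc1OCOC | intermediate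
22 | 1-[2,4-bis(methoxymethoxy)-5-(2-methylbut-3-en-2-yl)phenyl]-3-[4,5-bis(methoxymethoxy)-2,3-bis(3-methylbut-2-en-1-yl)phenyl]propane | C=CC(C)(C)c1cc(CCCc2cc(OCOC)c(OCOC)c(CC=C(C)C)c2CC=C(C)C)c(OCOC)cc1OCOC | intermediate
23 | kazinol C, 5-{3-[2,4-dihydroxy-5-(2-methylbut-3-en-2-yl)phenyl]propyl}-3,4-bis(3-methylbut-2-en-1-yl)benzene-1,2-diol | C=CC(C)(C)c1cc(CCCc2cc(O)c(O)c(CC=C(C)C)c2CC=C(C)C)c(O)cc1O | target

**Step count and risks**

Total step count: 15. Longest linear sequence: 9 steps (steps 1–6 or steps 7–12, then steps 13–15).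

Steps most likely to fail:

Step 13. The second benzylation may stall at the crowded tertiary carbanion of 20. Chloride 9 may be lost to self-condensation or hydrolysis before it is captured, and some homo-dialkylation by 18 may occur in the first stage. The fallback changes the linchpin to methyl phenyl sulfone, whose mono-sulfonyl carbanions are smaller and far more nucleophilic. It sets out from 18: lithiated methyl phenyl sulfone (n-BuLi, THF, −78 °C, twofold excess) should give 1-[2-(phenylsulfonyl)ethyl]-4,5-bis(methoxymethoxy)-2,3-bis(3-methylbut-2-en-1-yl)benzene F1. Deprotonation of F1 with n-BuLi at −78 °C and alkylation with 9 should give racemic 1-[2,4-bis(methoxymethoxy)-5-(2-methylbut-3-en-2-yl)phenyl]-3-[4,5-bis(methoxymethoxy)-2,3-bis(3-methylbut-2-en-1-yl)phenyl]-2-(phenylsulfonyl)propane F2. Mg in MeOH then removes the single sulfonyl group and the route is rejoined at 22.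

Step 3. The rearrangement may suffer from migration to C3, further thermal isomerisation or cyclisation of the ortho-allyl phenol, and loss of the prenyl group. The fallback makes the quaternary benzylic carbon by cross-coupling. It sets out from 1: bromination at C5 (Br2, AcOH) should give 5-bromo-2,4-dihydroxybenzaldehyde F3, and MOMCl with iPr2NEt should give 5-bromo-2,4-bis(methoxymethoxy)benzaldehyde F4. A γ-selective Suzuki–Miyaura allylation of F4 with 3-methylbut-2-en-1-ylboronic acid pinacol ester (Pd(OAc)2, a bulky electron-rich phosphine such as 1,1'-bis(di-tert-butylphosphino)ferrocene, K3PO4, aqueous THF) should place the 2-methylbut-3-en-2-yl group on C5 and rejoin the route at 6.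

Step 10. The second coupling at the bromide flanked by two substituents may be incomplete, the prenyl group may be delivered with allylic transposition, and protodebromination may compete. The fallback moves the coupling to the alcohol oxidation level so that a more reactive organozinc can be used. It sets out from 13: NaBH4 in MeOH should give [2,3-dibromo-4,5-bis(methoxymethoxy)phenyl]methanol F5. A twofold linear-selective Negishi coupling of F5 with prenylzinc bromide (from 2 and Zn dust, LiCl, THF; one extra equivalent is consumed by the hydroxyl group) under Pd(OAc)2 and the biarylphosphine CPhos in THF at rt should give the diprenyl alcohol, rejoining the route at 16.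

**Further compounds**

F1 | step 13 | 1-[2-(phenylsulfonyl)ethyl]-4,5-bis(methoxymethoxy)-2,3-bis(3-methylbut-2-en-1-yl)benzene | COCOc1cc(CCS(=O)(=O)c2ccccc2)c(CC=C(C)C)c(CC=C(C)C)c1OCOC
F2 | step 13 | racemic 1-[2,4-bis(methoxymethoxy)-5-(2-methylbut-3-en-2-yl)phenyl]-3-[4,5-bis(methoxymethoxy)-2,3-bis(3-methylbut-2-en-1-yl)phenyl]-2-(phenylsulfonyl)propane | C=CC(C)(C)c1cc(CC(Cc2cc(OCOC)c(OCOC)c(CC=C(C)C)c2CC=C(C)C)S(=O)(=O)c2ccccc2)c(OCOC)cc1OCOC
F3 | step 3 | 5-bromo-2,4-dihydroxybenzaldehyde | O=Cc1cc(Br)c(O)cc1O
F4 | step 3 | 5-bromo-2,4-bis(methoxymethoxy)benzaldehyde | COCOc1cc(OCOC)c(C=O)cc1Br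
F5 | step 10 | [2,3-dibromo-4,5-bis(methoxymethoxy)phenyl]methanol | COCOc1cc(CO)c(Br)c(Br)c1OCOC
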